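Start at early times, with the earlier runs and the flask they must forecast.

| flask | X | E | remark | time |
|---|---|---|---|---|
| south | 20 mM | 0.40 equiv | run made earlier |  |
| east | 20 mM | 1.6 equiv | run made earlier |  |
| north-west | 10 mM | 0.80 equiv | run made earlier |  |
| flask | 20 mM | 0.800 equiv |  | 25 min |

| run | time / min | Q / % |
|---|---|---|
| south | 0.167 | 9.0 |
| south | 0.333 | 16.0 |
| south | 0.667 | 22.1 |
| south | 1.50 | 19.9 |
| south | 3.00 | 19.3 |
| south | 8.00 | 11.4 |
| south | 15.0 | 12.6 |
| east | 0.167 | 31.1 |
| east | 0.333 | 38.4 |
| east | 0.667 | 34.3 |
| east | 1.50 | 26.3 |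
| east | 3.00 | 17.8 |
| east | 8.00 | 15.9 |
| east | 15.0 | 16.7 |
| north-west | 0.167 | 12.7 |
| north-west | 0.500 | 22.6 |
| north-west | 1.50 | 30.6 |
| north-west | 5.00 | 21.2 |
| north-west | 15.0 | 15.9 |

(standard deviation of a reading: 1 percentage point)
- time, not beyond 25 min, at which the flask holds most Q
- the amount of Q, in percent of the X charged, at that time
- earliest time at which at least nineteen twentieths of that best amount are there, in min
- latest time at which they still are, in min
- what may be going on: X + E <-> L + Q; Q + E <-> L + J; 2 E -> G

Take the first readings, at 0.167 min: south shows 9.0 % of Q and east 31.1 %, a factor 3.46 for a factor 4.00 in E, so early Q follows [E] closely. Now take the highest readings: south 22.1 % at 0.667 min, east 38.4 % at 0.333 min, a factor 1.74 against the same factor 4.00 in E.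

Draw a straight line in equivalents between south and east: the flask, with E the limiting reagent at 0.800 equiv, gets 27.5 %. Distrust that link, since two peaks do not show what shape joins them. Reforge it by counting doublings of E instead. East lies two doublings above south and wins 8.1 percentage points on each: call this the doubling gain, the points of peak Q won each time the charge of E doubles at fixed [X]. The flask lies 1.00 doubling above south, so commit to 30.2 %, above the line. Two readings set this gain, each good to 1 point.

The forecast, reached by a rough integration of rates, gives 30 % at 0.55 min, with the window from 0.4 min to 1 min: “Q peaks near 30% at about 0.55 min”.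

The flask gives 30.0 % at 0.653 min, a factor 1.19 later than the forecast, and holds the share of it asked for from 0.427 min to 1.02 min.

    X + E ⇌ L + Q (K = 0.650, k = 1.63 M⁻¹ s⁻¹)
    Q + E ⇌ L + J (K = 3.50, k = 0.688 M⁻¹ s⁻¹)
    2 E → G (k = 0.0682 M⁻¹ s⁻¹)

The committed 30.2 % stands 0.20 points above the flask's peak. Carry it on to the neighbouring flask, charged with 2.00 equiv of E and otherwise the same. Starting from the flask's 30.0 %, that charge lies 1.32 doublings higher, so the gain predicts 40.7 %. The neighbouring flask reaches 40.3 % of Q.

The data stem from a simulated flask on assumed constants.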